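**Plan**

1. Retrosynthetic cuts, in order: (a) the bond from resorcinol ring C to the CH that carries the 2,4-dihydroxyphenyl group, which opens the seven-membered ring D to a stilbene; (b) the bond from C4 of the central benzene ring A to that stilbene, traced back to a C4–O group; (c) in each dihydrofuran (rings B and B′) the aryl–O bond and the C3–aryl bond to ring A, which leaves a benzene-1,2:4,5-diyne equivalent and two molecules of one trans-stilbene oxide.
2. Enabling feature: in rings B and B′ the oxygen and C3 sit on neighbouring carbons of ring A, both rings are (2R,3R) and are exchanged by a twofold axis through C4 and C8 of the tetrahydrobenzo[1,2-b:5,4-b']difuran core, and C4 lies between the two C3-bearing carbons. One alkoxy group at C4 can therefore steer two aryne additions and then become the coupling site.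
3. Forward order: pterostilbene → aryl triflate → (S,S)-oxirane 3; 1,3-bis(benzyloxy)benzene → bis(o-silylaryl triflate) 13; 13 + 2 × 3 → rings B and B′ in one operation, each oxirane enlarged by two aryne carbons (17); C4–O → C4–styryl (24); acid closes ring D (25); deprotection.
4. Stereochemistry: one Shi epoxidation supplies all four dihydrofuran centres (the C–O centre is carried over, C3 closes trans to it). The fifth centre is set by the adjacent furan C3 centre in the cationic ring closure.
5. Protecting groups: the para oxygens are triflates in the key step (this decides which oxirane C–O bond opens) and pivalates through the palladium and acid steps; the methyl ethers of pterostilbene come off last.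

Key step: step 8

Remark: locants are those of benzo[1,2-b:5,4-b']difuran (O1, C2, C3, C3a, C4, C4a, C5, C6, O7, C7a, C8, C8a).
Remark: the closure of ring D is assumed to give the diastereomer of the target (aryl group cis to H-3 of the fused dihydrofuran), the arrangement that keeps the aryl group out of the plane of the peri-methoxylated ring C.
Remark: the L-series epoxidation ketone of step 2 is taken as a purchased catalyst.

**Route**

Step 1
Reactants: 1 pterostilbene
Product: 2 4-[(E)-2-(3,5-dimethoxyphenyl)ethenyl]phenyl trifluoromethanesulfonate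
Conditions: Tf2O, pyridine, CH2Cl2, 0 °C
Reagents that add atoms: trifluoromethanesulfonic anhydride O=S(=O)(OS(=O)(=O)C(F)(F)F)C(F)(F)F
Why: O-sulfonylation of the phenol; triflate is the most electron-withdrawing sulfonate that is easy to install, and it later decides which C–O bond of the oxirane opens.

Step 2
Reactants: 2 4-[(E)-2-(3,5-dimethoxyphenyl)ethenyl]phenyl trifluoromethanesulfonate
Product: 3 4-[(2S,3S)-3-(3,5-dimethoxyphenyl)oxiran-2-yl]phenyl trifluoromethanesulfonate
Conditions: 1,2:4,5-di-O-isopropylidene-β-L-erythro-2,3-hexodiulo-2,6-pyranose (0.3 equiv), Oxone (2KHSO5·KHSO4·K2SO4), K2CO3, Bu4NHSO4, MeCN/CH2(OMe)2, aq. Na2B4O7 buffer, 0 °C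
Reagents that add atoms: potassium peroxymonosulfate (active part of Oxone) [K+].[O-]S(=O)(=O)OO
Why: Shi asymmetric epoxidation of a trans-disubstituted olefin by the chiral dioxirane formed in the flask; the L-series ketone transfers oxygen through the spiro transition state to the face that gives the (S,S)-oxirane (the D-fructose-derived ketone gives R,R), and both centres arise in this one syn transfer.

Step 3
Reactants: 4 1,3-bis(benzyloxy)benzene
Product: 7 2,6-bis(benzyloxy)phenol, via aryllithium 5 (not isolated), via boronate 6 (not isolated)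
Conditions: n-BuLi, THF, 0 °C → rt; B(OMe)3, −78 °C → rt; 30% H2O2, 0 °C → rt
Reagents that add atoms: hydrogen peroxide OO
Why: directed ortho-lithiation between the two benzyloxy groups, borylation and boronate oxidation (1,2-shift of aryl from boron to oxygen) place the third oxygen at C2.

Step 4
Reactants: 7 2,6-bis(benzyloxy)phenol
Product: 8 1,3-bis(benzyloxy)-2-(methoxymethoxy)benzene
Conditions: MOMCl, i-Pr2NEt, CH2Cl2, 0 °C → rt
Reagents that add atoms: chloromethyl methyl ether COCCl
Why: O-alkylation of the phenol to the MOM acetal, which tolerates hydrogenolysis, organolithium and fluoride and cannot be expelled by a neighbouring aryl anion.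

Step 5
Reactants: 8 1,3-bis(benzyloxy)-2-(methoxymethoxy)benzene
Product: 9 2-(methoxymethoxy)benzene-1,3-diol
Conditions: H2 (1 atm), 10% Pd/C, EtOAc/MeOH, rt
Reagents that add atoms: none
Why: hydrogenolysis of the two benzyl ethers frees the outer phenols while the acetal stays.

Step 6
Reactants: 9 2-(methoxymethoxy)benzene-1,3-diol
Product: 10 4,6-dibromo-2-(methoxymethoxy)benzene-1,3-diol
Conditions: NBS (2.05 equiv), MeCN, −20 → 0 °C
Reagents that add atoms: N-bromosuccinimide O=C1CCC(=O)N1Br
Why: electrophilic aromatic bromination; C4 and C6 are each ortho to one hydroxyl and para to the other, whereas C5 is meta to both.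

Step 7
Reactants: 10 4,6-dibromo-2-(methoxymethoxy)benzene-1,3-diol
Product: 13 2-(methoxymethoxy)-4,6-bis(trimethylsilyl)-1,3-phenylene bis(trifluoromethanesulfonate), via bis(silyl ether) 11 (not isolated), via dilithium diolate 12 (not isolated)
Conditions: (Me3Si)2NH, THF, 65 °C, evaporate; n-BuLi (2.2 equiv), THF, −78 → −40 °C; Tf2O (2.4 equiv), −78 °C → rt
Reagents that add atoms: hexamethyldisilazane C[Si](C)(C)N[Si](C)(C)C; trifluoromethanesulfonic anhydride O=S(=O)(OS(=O)(=O)C(F)(F)F)C(F)(F)F
Why: the standard assembly of an o-silylaryl triflate, done twice on one ring: O-silylation, bromine–lithium exchange with 1,3 O→C silyl migration (retro-Brook rearrangement), and O-triflation of the phenoxide.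

Step 8
Reactants: 13 2-(methoxymethoxy)-4,6-bis(trimethylsilyl)-1,3-phenylene bis(trifluoromethanesulfonate); 3 4-[(2S,3S)-3-(3,5-dimethoxyphenyl)oxiran-2-yl]phenyl trifluoromethanesulfonate (5 equiv, excess recoverable)
Product: 17 [(2R,3R,5R,6R)-3,5-bis(3,5-dimethoxyphenyl)-4-(methoxymethoxy)-2,3,5,6-tetrahydrobenzo[1,2-b:5,4-b']difuran-2,6-diyl]di-4,1-phenylene bis(trifluoromethanesulfonate), via aryne 14 (not isolated), via mono-adduct 15 (not isolated), via aryne 16 (not isolated)
Conditions: CsF (6 equiv), MeCN/toluene 1:3, 13 added over 6 h, 40 °C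
Reagents that add atoms: none
Why: Proposed new method: fluoride removes a Me3Si group of 13 and the adjacent triflate leaves to give aryne 14; the oxirane oxygen of 3 adds to the aryne carbon remote from the OCH2OCH3 group, because this inductively withdrawing alkoxy group beside the triple bond makes the distal carbon the electrophilic one and stabilises the aryl anion that develops next to it, and the aryl-oxonium zwitterion then ionises at the oxirane carbon bearing the 3,5-dimethoxyphenyl ring (the other benzylic carbon is deactivated by the para-triflyloxy group) and collapses by C–C bond formation; 15 repeats the sequence through aryne 16. The closest known reaction type is the fluoride-induced insertion of benzyne into the benzylic C–O bond of styrene oxide to give a dihydrobenzofuran; new are the 2,3-diaryl oxirane, the transfer of its configuration and the twofold use on one benzene ring. Each new five-membered ring is the three-membered oxirane enlarged by the two aryne carbons: the aryl–O bond forms first and the ring closes by recombination of the aryl anion with the benzylic cation (C3–C3a bond, formally a 1,3-shift of carbon from oxygen to the ortho carbon). The C–O centre of the oxirane is not touched and becomes C2 (S in 3, R in 17 only through a change of CIP priorities), and C3 is set by this neighbouring centre because the ring closes with the two aryl groups trans, which corresponds to retention at the migrating carbon; one enantiomer of 3 used twice gives the C2-symmetric 2R,3R,5R,6R product. The step needs site selectivity on each aryne, secured by the 4-alkoxy group beside the triple bond (an ether, unlike a halide, is also not expelled by the neighbouring aryl anion), the right choice between the two benzylic C–O bonds, secured by triflate against dimethoxyphenyl, and ring closure faster than protonation of the zwitterion, favoured by excess 3, little acetonitrile and slow release of the aryne.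

Step 9
Reactants: 17 bis(aryl triflate) from step 8
Product: 19 [(2R,3R,5R,6R)-3,5-bis(3,5-dimethoxyphenyl)-4-(methoxymethoxy)-2,3,5,6-tetrahydrobenzo[1,2-b:5,4-b']difuran-2,6-diyl]di-4,1-phenylene bis(2,2-dimethylpropanoate), via bisphenol 18 (not isolated)
Conditions: Et4NOH (35% aq., 4.5 equiv), 1,4-dioxane, rt, evaporate; PivCl, pyridine, CH2Cl2, 0 °C → rt
Reagents that add atoms: pivaloyl chloride CC(C)(C)C(Cl)=O
Why: hydroxide attacks sulfur of the aryl triflates (S–O cleavage) and the freed phenoxides are acylated; pivalate is inert to palladium, keeps the para oxygen a poor donor in the acidic steps and is removed at the end by methanolysis.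

Step 10
Reactants: 19 dipivalate MOM ether
Product: 20 [(2R,3R,5R,6R)-3,5-bis(3,5-dimethoxyphenyl)-4-hydroxy-2,3,5,6-tetrahydrobenzo[1,2-b:5,4-b']difuran-2,6-diyl]di-4,1-phenylene bis(2,2-dimethylpropanoate)
Conditions: HCl (2 M in MeOH), THF, 40 °C
Reagents that add atoms: none
Why: acid-catalysed acetal exchange removes the MOM group, while the benzylic C–O bonds of the dihydrofurans are protected against ionisation by the para-acyloxy groups.

Step 11
Reactants: 20 C4 phenol
Product: 21 [(2R,3R,5R,6R)-3,5-bis(3,5-dimethoxyphenyl)-4-{[(trifluoromethyl)sulfonyl]oxy}-2,3,5,6-tetrahydrobenzo[1,2-b:5,4-b']difuran-2,6-diyl]di-4,1-phenylene bis(2,2-dimethylpropanoate)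
Conditions: Tf2O, pyridine, DMAP (cat.), CH2Cl2, 0 °C → rt
Reagents that add atoms: trifluoromethanesulfonic anhydride O=S(=O)(OS(=O)(=O)C(F)(F)F)C(F)(F)F
Why: O-triflation of the hindered phenol turns the C4–O group into a cross-coupling electrophile.

Step 12
Reactants: 22 1-ethynyl-2,4-dimethoxybenzene
Product: 23 2-[(E)-2-(2,4-dimethoxyphenyl)ethenyl]-4,4,5,5-tetramethyl-1,3,2-dioxaborolane
Conditions: pinacolborane, Cp2Zr(H)Cl (5 mol %), Et3N (10 mol %), 60 °C, neat
Reagents that add atoms: pinacolborane CC1(C)OBOC1(C)C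
Why: zirconium-catalysed syn hydroboration of the terminal alkyne puts boron on the terminal carbon and gives the (E)-alkenylboronate.

Step 13
Reactants: 21 C4 triflate; 23 2-[(E)-2-(2,4-dimethoxyphenyl)ethenyl]-4,4,5,5-tetramethyl-1,3,2-dioxaborolane
Product: 24 [(2R,3R,5R,6R)-4-[(E)-2-(2,4-dimethoxyphenyl)ethenyl]-3,5-bis(3,5-dimethoxyphenyl)-2,3,5,6-tetrahydrobenzo[1,2-b:5,4-b']difuran-2,6-diyl]di-4,1-phenylene bis(2,2-dimethylpropanoate)
Conditions: Pd(OAc)2 (5 mol %), SPhos (10 mol %), K3PO4, toluene/H2O 10:1, 90 °C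
Reagents that add atoms: none
Why: Suzuki–Miyaura coupling in which the bulky electron-rich biarylphosphine supports oxidative addition of zerovalent palladium into the doubly ortho-substituted aryl triflate; the olefin geometry of 23 is retained.

Step 14
Reactants: 24 C4 stilbene
Product: 25 hexa-O-methyl-di-O-pivaloyl derivative of the target (ring D closed; all five stereocentres R)
Conditions: TsOH·H2O (0.2 equiv), CH2Cl2, 0 °C → rt
Reagents that add atoms: none
Why: the acid protonates the stilbene at the carbon next to ring A, and the resulting 2,4-dimethoxybenzylic cation is captured by the ortho position of a neighbouring 3,5-dimethoxyphenyl ring (intramolecular Friedel–Crafts alkylation to the seven-membered ring; the two such rings are equivalent by the twofold axis), the new centre being set by the adjacent furan C3 centre with the aryl group pseudo-axial, cis to that centre's hydrogen.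

Step 15
Reactants: 25 hexa-O-methyl-di-O-pivaloyl derivative of the target
Product: 27 CNP0154047.1 (target octaphenol), via dipivalate 26 (not isolated)
Conditions: BBr3 (1.0 M in CH2Cl2, 14 equiv), CH2Cl2, −78 → 0 °C; MeOH, evaporate; K2CO3, degassed MeOH, rt
Reagents that add atoms: none
Why: Lewis-acid cleavage of the six aryl methyl ethers (boron coordination, then attack of bromide on methyl) followed by base-catalysed methanolysis of the two aryl pivalates; no stereocentre is touched because the para-acyloxy groups keep the dihydrofuran C2–O bonds from ionising.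

**Compound list**

1 | pterostilbene, 4-[(E)-2-(3,5-dimethoxyphenyl)ethenyl]phenol | COc1cc(/C=C/c2ccc(O)cc2)cc(OC)c1 | starting material
2 | 4-[(E)-2-(3,5-dimethoxyphenyl)ethenyl]phenyl trifluoromethanesulfonate | COc1cc(/C=C/c2ccc(OS(=O)(=O)C(F)(F)F)cc2)cc(OC)c1 | intermediate
3 | 4-[(2S,3S)-3-(3,5-dimethoxyphenyl)oxiran-2-yl]phenyl trifluoromethanesulfonate | COc1cc([C@@H]2O[C@H]2c2ccc(OS(=O)(=O)C(F)(F)F)cc2)cc(OC)c1 | intermediate
4 | 1,3-bis(benzyloxy)benzene | c1ccc(COc2cccc(OCc3ccccc3)c2)cc1 | starting material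
5 | [2,6-bis(benzyloxy)phenyl]lithium | [Li]c1c(OCc2ccccc2)cccc1OCc1ccccc1 | intermediate (not isolated)
6 | dimethyl [2,6-bis(benzyloxy)phenyl]boronate | COB(OC)c1c(OCc2ccccc2)cccc1OCc1ccccc1 | intermediate (not isolated)
7 | 2,6-bis(benzyloxy)phenol | Oc1c(OCc2ccccc2)cccc1OCc1ccccc1 | intermediate
8 | 1,3-bis(benzyloxy)-2-(methoxymethoxy)benzene | COCOc1c(OCc2ccccc2)cccc1OCc1ccccc1 | intermediate
9 | 2-(methoxymethoxy)benzene-1,3-diol | COCOc1c(O)cccc1O | intermediate
10 | 4,6-dibromo-2-(methoxymethoxy)benzene-1,3-diol | COCOc1c(O)c(Br)cc(Br)c1O | intermediate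
11 | 4,6-dibromo-2-(methoxymethoxy)-1,3-bis(trimethylsilyloxy)benzene | COCOc1c(O[Si](C)(C)C)c(Br)cc(Br)c1O[Si](C)(C)C | intermediate (not isolated)
12 | dilithium 2-(methoxymethoxy)-4,6-bis(trimethylsilyl)benzene-1,3-diolate | COCOc1c([O-])c([Si](C)(C)C)cc([Si](C)(C)C)c1[O-].[Li+].[Li+] | intermediate (not isolated)
13 | 2-(methoxymethoxy)-4,6-bis(trimethylsilyl)-1,3-phenylene bis(trifluoromethanesulfonate) | COCOc1c(OS(=O)(=O)C(F)(F)F)c([Si](C)(C)C)cc([Si](C)(C)C)c1OS(=O)(=O)C(F)(F)F | intermediate
14 | 3-(methoxymethoxy)-4-(triflyloxy)-5-(trimethylsilyl)benzyne (1,2-didehydrobenzene) | COCOC1=C(OS(=O)(=O)C(F)(F)F)C([Si](C)(C)C)=CC#C1 | intermediate (not isolated)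
15 | (2R,3R)-3-(3,5-dimethoxyphenyl)-4-(methoxymethoxy)-2-[4-(triflyloxy)phenyl]-6-(trimethylsilyl)-2,3-dihydro-1-benzofuran-5-yl trifluoromethanesulfonate | FC(F)(F)S(=O)(=O)Oc1ccc(cc1)[C@@H]1Oc2cc([Si](C)(C)C)c(OS(=O)(=O)C(F)(F)F)c(OCOC)c2[C@H]1c1cc(OC)cc(OC)c1 | intermediate (not isolated)
16 | 5,6-didehydro aryne from 15: 4-[(2R,3R)-5,6-didehydro-3-(3,5-dimethoxyphenyl)-4-(methoxymethoxy)-2,3-dihydro-1-benzofuran-2-yl]phenyl trifluoromethanesulfonate | FC(F)(F)S(=O)(=O)Oc1ccc(cc1)[C@@H]1OC2=CC#CC(OCOC)=C2[C@H]1c1cc(OC)cc(OC)c1 | intermediate (not isolated)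
17 | [(2R,3R,5R,6R)-3,5-bis(3,5-dimethoxyphenyl)-4-(methoxymethoxy)-2,3,5,6-tetrahydrobenzo[1,2-b:5,4-b']difuran-2,6-diyl]di-4,1-phenylene bis(trifluoromethanesulfonate) | FC(F)(F)S(=O)(=O)Oc1ccc(cc1)[C@@H]1Oc2cc3O[C@@H](c4ccc(OS(=O)(=O)C(F)(F)F)cc4)[C@H](c4cc(OC)cc(OC)c4)c3c(OCOC)c2[C@H]1c1cc(OC)cc(OC)c1 | intermediate
18 | 4,4'-[(2R,3R,5R,6R)-3,5-bis(3,5-dimethoxyphenyl)-4-(methoxymethoxy)-2,3,5,6-tetrahydrobenzo[1,2-b:5,4-b']difuran-2,6-diyl]diphenol | Oc1ccc(cc1)[C@@H]1Oc2cc3O[C@@H](c4ccc(O)cc4)[C@H](c4cc(OC)cc(OC)c4)c3c(OCOC)c2[C@H]1c1cc(OC)cc(OC)c1 | intermediate (not isolated)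
19 | dipivalate of 18 | CC(C)(C)C(=O)Oc1ccc(cc1)[C@@H]1Oc2cc3O[C@@H](c4ccc(OC(=O)C(C)(C)C)cc4)[C@H](c4cc(OC)cc(OC)c4)c3c(OCOC)c2[C@H]1c1cc(OC)cc(OC)c1 | intermediate
20 | 4-hydroxy analogue of 19 (MOM removed) | CC(C)(C)C(=O)Oc1ccc(cc1)[C@@H]1Oc2cc3O[C@@H](c4ccc(OC(=O)C(C)(C)C)cc4)[C@H](c4cc(OC)cc(OC)c4)c3c(O)c2[C@H]1c1cc(OC)cc(OC)c1 | intermediate
21 | 4-triflyloxy analogue of 19 | CC(C)(C)C(=O)Oc1ccc(cc1)[C@@H]1Oc2cc3O[C@@H](c4ccc(OC(=O)C(C)(C)C)cc4)[C@H](c4cc(OC)cc(OC)c4)c3c(OS(=O)(=O)C(F)(F)F)c2[C@H]1c1cc(OC)cc(OC)c1 | intermediate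
22 | 1-ethynyl-2,4-dimethoxybenzene | COc1ccc(C#C)c(OC)c1 | starting material
23 | 2-[(E)-2-(2,4-dimethoxyphenyl)ethenyl]-4,4,5,5-tetramethyl-1,3,2-dioxaborolane | COc1ccc(/C=C/B2OC(C)(C)C(C)(C)O2)c(OC)c1 | intermediate
24 | 4-[(E)-2-(2,4-dimethoxyphenyl)ethenyl] analogue of 19 | CC(C)(C)C(=O)Oc1ccc(cc1)[C@@H]1Oc2cc3O[C@@H](c4ccc(OC(=O)C(C)(C)C)cc4)[C@H](c4cc(OC)cc(OC)c4)c3c(/C=C/c4ccc(OC)cc4OC)c2[C@H]1c1cc(OC)cc(OC)c1 | intermediate
25 | hexa-O-methyl-di-O-pivaloyl derivative of the target (methyl ethers on both resorcinol rings and on the 2,4-dioxygenated ring, pivalates on the two 4-oxyphenyl groups, all five centres R) | CC(C)(C)C(=O)Oc1ccc([C@@H]2Oc3cc4c5c(c3[C@H]2c2cc(OC)cc(OC)c2)C[C@H](c2ccc(OC)cc2OC)c2c(OC)cc(OC)cc2[C@H]5[C@H](c2ccc(OC(=O)C(C)(C)C)cc2)O4)cc1 | intermediate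
26 | di-O-pivaloyl derivative of the target (six free phenols) | CC(C)(C)C(=O)Oc1ccc([C@@H]2Oc3cc4c5c(c3[C@H]2c2cc(O)cc(O)c2)C[C@H](c2ccc(O)cc2O)c2c(O)cc(O)cc2[C@H]5[C@H](c2ccc(OC(=O)C(C)(C)C)cc2)O4)cc1 | intermediate (not isolated)
27 | CNP0154047.1 | Oc1ccc([C@@H]2Oc3cc4c5c(c3[C@H]2c2cc(O)cc(O)c2)C[C@H](c2ccc(O)cc2O)c2c(O)cc(O)cc2[C@H]5[C@H](c2ccc(O)cc2)O4)cc1 | target

**Step count**

Total: 15 steps. Longest linear sequence: 12 steps (steps 3–11 and 13–15, from 4).

**Steps most likely to fail**

Step 8 (Proposed new method). The oxirane oxygen may lose the competition for the aryne to fluoride, acetonitrile or the electron-rich aryl rings. The zwitterion may be protonated or undergo a hydride shift before the ring closes. The wrong benzylic C–O bond may open, and the second aryne may fail after the first insertion. The fallback uses known chemistry only and sets out from 13. CsF-promoted reaction of both arynes with commercial 3,5-dimethoxybenzoic acid (carboxylate O-arylation, then acyl transfer to the aryl anion, the known route from arynes and carboxylic acids to o-hydroxyaryl ketones, with the same site rule) should give [4,6-dihydroxy-2-(methoxymethoxy)-1,3-phenylene]bis[(3,5-dimethoxyphenyl)methanone] F1. NaBH4 in MeOH should reduce it to the bis(benzhydrol) F2. The o-quinone methides released from F2 under mild base would be trapped in a [4+1] annulation by the benzylic sulfur ylide generated with base from the 4-(benzyloxy)benzyl sulfonium tetrafluoroborate of isothiocineole F3. F3 is made from the commercial sulfide, 4-(benzyloxy)benzyl bromide and NaBF4; the enantiomer of the sulfide is chosen to give the 2R series. The annulation closes each ring trans and should give the bis(benzyl ether) F4. Hydrogenolysis of F4 (H2, Pd/C) gives bisphenol 18, where the route is rejoined at the acylation half of step 9.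

Step 13. Transmetalation and reductive elimination at a palladium centre flanked by two benzhydryl-type ortho substituents may be slow, so that S–O hydrolysis of the triflate back to the phenol and loss of the pivalates take over. The fallback sets out from 21 and the alkyne 22. Sonogashira coupling (PdCl2(PPh3)2, CuI, Et3N, DMF, 70 °C), in which the linear copper acetylide is far less sensitive to the ortho groups, should give the diarylalkyne F5. Semihydrogenation over Pb(OAc)2-poisoned Pd/CaCO3 with quinoline gives the (Z)-stilbene F6. Protonation of F6 under the conditions of step 14 gives the same benzylic cation as 24, so the route is rejoined at 25.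

Step 7. The second bromine–lithium exchange may stay incomplete, or the aryllithium may be protonated before the silyl group migrates, which leaves mono-silylated or silicon-free phenols. The fallback sets out from 9. Isopropyl isocyanate with catalytic Et3N gives 2-(methoxymethoxy)-1,3-phenylene bis(N-isopropylcarbamate) F7. N-Silylation in the flask (TMSOTf, TMEDA) and carbamate-directed ortho-lithiation (n-BuLi, TMEDA, Et2O, −78 °C) with Me3SiCl quench at the only two free ortho positions gives the 4,6-bis(trimethylsilyl) bis(carbamate) F8. Cleavage of the carbamates (Et2NH, DBU, MeCN, 40 °C) and triflation of the phenoxides with PhNTf2 in the same flask gives 13.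

**Further compounds**

F1 | step 8 | [4,6-dihydroxy-2-(methoxymethoxy)-1,3-phenylene]bis[(3,5-dimethoxyphenyl)methanone] | COCOc1c(C(=O)c2cc(OC)cc(OC)c2)c(O)cc(O)c1C(=O)c1cc(OC)cc(OC)c1
F2 | step 8 | 4,6-bis[(3,5-dimethoxyphenyl)(hydroxy)methyl]-5-(methoxymethoxy)benzene-1,3-diol (mixture of diastereomers, both carbinol centres are lost in the next operation) | COCOc1c(C(O)c2cc(OC)cc(OC)c2)c(O)cc(O)c1C(O)c1cc(OC)cc(OC)c1
F3 | step 8 | 6-[4-(benzyloxy)benzyl]-4,7,7-trimethyl-6-thiabicyclo[3.2.1]octan-6-ium tetrafluoroborate (from a single enantiomer of isothiocineole, whose hand the structure does not show; one diastereomer at sulfur expected, configuration at sulfur not specified) | CC1CCC2CC1[S+](Cc1ccc(OCc3ccccc3)cc1)C2(C)C.F[B-](F)(F)F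
F4 | step 8 | (2R,3R,5R,6R)-2,6-bis[4-(benzyloxy)phenyl]-3,5-bis(3,5-dimethoxyphenyl)-4-(methoxymethoxy)-2,3,5,6-tetrahydrobenzo[1,2-b:5,4-b']difuran | c1ccccc1COc1ccc(cc1)[C@@H]1Oc2cc3O[C@@H](c4ccc(OCc5ccccc5)cc4)[C@H](c4cc(OC)cc(OC)c4)c3c(OCOC)c2[C@H]1c1cc(OC)cc(OC)c1
F5 | step 13 | 4-[(2,4-dimethoxyphenyl)ethynyl] analogue of 19 | CC(C)(C)C(=O)Oc1ccc(cc1)[C@@H]1Oc2cc3O[C@@H](c4ccc(OC(=O)C(C)(C)C)cc4)[C@H](c4cc(OC)cc(OC)c4)c3c(C#Cc4ccc(OC)cc4OC)c2[C@H]1c1cc(OC)cc(OC)c1
F6 | step 13 | 4-[(Z)-2-(2,4-dimethoxyphenyl)ethenyl] analogue of 19 | CC(C)(C)C(=O)Oc1ccc(cc1)[C@@H]1Oc2cc3O[C@@H](c4ccc(OC(=O)C(C)(C)C)cc4)[C@H](c4cc(OC)cc(OC)c4)c3c(/C=C\c4ccc(OC)cc4OC)c2[C@H]1c1cc(OC)cc(OC)c1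
F7 | step 7 | 2-(methoxymethoxy)-1,3-phenylene bis(N-isopropylcarbamate) | COCOc1c(OC(=O)NC(C)C)cccc1OC(=O)NC(C)C
F8 | step 7 | 2-(methoxymethoxy)-4,6-bis(trimethylsilyl)-1,3-phenylene bis(N-isopropylcarbamate) | COCOc1c(OC(=O)NC(C)C)c([Si](C)(C)C)cc([Si](C)(C)C)c1OC(=O)NC(C)C
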